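The readings are calculated with constants of no real substance; noise was put on by code.

A flask cannot hold more product than the partner it has received, if each product takes up one partner. So before anything else I reckon, as a share of the solid substrate charged, how much product the partner allows:

ceiling = c(partner) / c(solid substrate) = 0.300 M / 0.30 M = 100%

I call this the partner ceiling, and what I watch is the gap beneath it.

| flask | solid substrate | partner | protic impurity | remark | time |
|---|---|---|---|---|---|
| Tuesday's | 0.30 M | 0.30 M (fed, over 12 min) | 0.18 M | run made earlier |  |
| Thursday's | 0.30 M | 0.30 M (fed, over 12 min) | 0.40 M | run made earlier |  |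
| alder | 0.30 M | 0.300 M (fed, over 12 min) | 0.150 M |  | 12 min |
| larch | 0.30 M | 0.300 M | 0.300 M | everything together at the start | 12 min |

| run | time / min | product / % | solid substrate / % |
|---|---|---|---|
| Tuesday's | 2.50 | 18.1 | 35.1 |
| Tuesday's | 5.00 | 37.4 | 9.3 |
| Tuesday's | 8.00 | 58.9 | 0 |
| Tuesday's | 10.0 | 72.7 | 0 |
| Tuesday's | 12.0 | 80.6 | 1.5 |
| Thursday's | 2.50 | 15.6 | 25.7 |
| Thursday's | 5.00 | 37.3 | 2.7 |
| Thursday's | 8.00 | 59.0 | 0.4 |
| Thursday's | 10.0 | 70.5 | 0 |
| Thursday's | 12.0 | 75.4 | 0.9 |

(standard deviation of a reading: 1 percentage point)

- solid substrate is a solid; its amount is given per volume of the solution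
- at the start none of the solid substrate is in solution
- what has only dissolved of solid substrate counts as not reacted

* which of the two ends with the higher amount of product, in percent of the solid substrate charged ("neither" if they lie within 2 percentage points) (alder / larch / neither)
* product at the end, in percent of the solid substrate charged, alder
* product at the end, in percent of the solid substrate charged, larch

Alder and larch have the same ceiling as Tuesday's run. Alder looks nearly like Tuesday's run: the same feed, with 0.150 M of protic impurity against 0.18 M. In a fed flask the ceiling climbs with the feed. At 5.00 min in Tuesday's run, 41.7% had gone in and product read 37.4%, while solid substrate read 9.3%, so 53.3% of the charge showed in neither reading.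

Tuesday's run ended 19 percentage points under the ceiling and Thursday's, with 0.40 M of impurity, 25 points under it. The gap therefore moved by 5.2 points across that change of impurity. Alder's feed ends at the asked time (12 min against 12 min), as Tuesday's did, so I expect alder a little above Tuesday's 80.6%, having less impurity.

Larch has its whole partner charge from the start and 12 min to use it, against twice alder's impurity. The gap of the two fed runs widened with impurity, so larch's 0.300 M counts against it. Against that, the feed had raised the ceiling of Tuesday's run to 41.7% at 5.00 min, while larch has 100% from the start, so I expect larch closer to the ceiling than alder, though I put no number on it.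

The forecast says larch, with alder at 81.5% (79% to 84%) and larch at 88% (74% to 97%), on the ground that “there is no feed limit, so I expect a higher yield”.

The flasks give alder 83.6% and larch 94.6%, so larch ends higher, 6.6 points above the forecast's figure for it. Against the ceiling of 100%, alder stops 16 points short with 16% of its partner unbound, and larch stops 5.4 points short with 5.4% unbound.

    solid substrate ⇌ dissolved substrate, rate k1*(cs1 - [dissolved substrate]) while solid is left; crystals form when [dissolved substrate] > cs1 (solubility = 0.120 M, k = 0.0990 s⁻¹)
    dissolved substrate + partner → product (k = 0.260 M⁻¹ s⁻¹)
    solid substrate + protic impurity → quenched substrate (k = 0.00760 M⁻¹ s⁻¹)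

Larch with 0.075 M of partner has its ceiling lowered to 25.0%, which makes partner the limiting reagent. That flask ends at 25.0% product with 0% of its partner left.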